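The plan hinges on breaking the bond between the allyl CH2 group and the fully substituted C5 of the six-membered dienone ring. Once the C5 methyl ether is traced back to a hydroxyl group, this uncovers an ortho-quinone with carbonyls at C5 and C6. The key step joins allyl-B(pin) to C5 of that quinone under a chiral phosphoric acid and so creates the fully substituted stereocentre and the cyclohexa-2,4-dienone at one stroke. It draws on the inequality of the two carbonyls: C6=O ends the push–pull chain O1–C7a=C7–C6=O and sits beside the 7-OMe group, whereas C5=O has only C4–H next to it. The precursor is trans-(2S,3S)-7-methoxy-3-methyl-2-(3,4,5-trimethoxyphenyl)-2,3-dihydrobenzofuran-5,6-dione.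

Key step: step 11

Remark on the chemistry (steps 7 and 8): reduction of a racemising 2-arylpropiophenone is assumed to follow Felkin–Anh control, so the (S)-carbinol forms together with (S)-C2; an SN2 closure of this pair would give the cis ring, so the ring is closed by ionisation.

Remark on the chemistry (step 11): the sense of induction of the acid on a quinone cannot be derived safely from aldehyde models; the (R)-acid is written, and its commercial antipode replaces it, with nothing else changed, if a trial run shows allyl delivery to the wrong face.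

Step 1
Reactants: 1 2,3,4-trihydroxybenzaldehyde
Product: 2 3,4-bis(benzyloxy)-2-hydroxybenzaldehyde
Conditions: BnBr (2.05 equiv), K2CO3 (2.1 equiv), DMF, N2, 0 °C → rt
Reagents that add atoms: benzyl bromide BrCc1ccccc1
Why: Williamson etherification; the 2-OH is tied to the aldehyde oxygen by a strong hydrogen bond and is the least acidic and least nucleophilic phenol, so two equivalents of halide with a weak base should stop at the 3,4-diether.

Step 2
Reactants: 2 3,4-bis(benzyloxy)-2-hydroxybenzaldehyde
Product: 3 3,4-bis(benzyloxy)-2-methoxybenzaldehyde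
Conditions: MeI (1.5 equiv), K2CO3 (2 equiv), DMF, 40 °C
Reagents that add atoms: methyl iodide CI
Why: Williamson etherification of the remaining chelated phenol, which yields to an excess of the small electrophile on gentle warming, nothing else in 2 being alkylatable.

Step 3
Reactants: 3 3,4-bis(benzyloxy)-2-methoxybenzaldehyde
Product: 5 3,4-bis(benzyloxy)-2-methoxyphenol, via aryl formate 4 (not isolated)
Conditions: mCPBA (1.3 equiv), CH2Cl2, 0 °C → rt; wash (aq NaHCO3/Na2S2O3), concentrate; K2CO3 (0.2 equiv), MeOH, rt
Reagents that add atoms: meta-chloroperbenzoic acid O=C(OO)c1cccc(Cl)c1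
Why: Baeyer–Villiger (Dakin-type) oxidation; in an aldehyde with ortho- and para-alkoxy groups the electron-rich aryl group migrates in preference to hydrogen, and the formate is then transesterified by methanol under conditions that leave the benzyl ethers alone.

Step 4
Reactants: 5 3,4-bis(benzyloxy)-2-methoxyphenol
Product: 6 3,4-bis(benzyloxy)-6-bromo-2-methoxyphenol
Conditions: NBS (1.0 equiv), i-Pr2NH (0.1 equiv), CH2Cl2, −40 → 0 °C, dark
Reagents that add atoms: N-bromosuccinimide O=C1CCC(=O)N1Br
Why: Electrophilic aromatic bromination steered by the free phenol; amine-catalysed NBS delivers bromine ortho to OH, C6 is the only open ortho/para site of the strongest donor (para is blocked by OBn), and one equivalent in the cold guards the electron-rich ring against oxidation.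

Step 5
Reactants: 6 3,4-bis(benzyloxy)-6-bromo-2-methoxyphenol
Product: 7 4,5-bis(benzyloxy)-1-bromo-3-methoxy-2-(methoxymethoxy)benzene
Conditions: MOMCl (1.3 equiv), K2CO3 (2 equiv), DMF, 0 °C → rt
Reagents that add atoms: chloromethyl methyl ether COCCl
Why: O-alkylation of the phenoxide to a formaldehyde acetal, a group that withstands the alkoxide bases of steps 6 and 7 and leaves under the same acid that closes the ring in step 8.

Step 6
Reactants: 7 4,5-bis(benzyloxy)-1-bromo-3-methoxy-2-(methoxymethoxy)benzene; 8 1-(3,4,5-trimethoxyphenyl)propan-1-one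
Product: 9 racemic 2-[4,5-bis(benzyloxy)-3-methoxy-2-(methoxymethoxy)phenyl]-1-(3,4,5-trimethoxyphenyl)propan-1-one
Conditions: Pd2(dba)3 (1 mol %), P(t-Bu)3 (2.5 mol %), NaOt-Bu (1.5 equiv), THF, 60 °C
Reagents that add atoms: none
Why: Buchwald–Hartwig-type palladium-catalysed α-arylation of a ketone enolate; the bulky electron-rich phosphine lets the electron-rich ortho-substituted bromide add oxidatively and speeds reductive elimination, the product rests as a hindered enolate that does not arylate twice, and the new bond is the later C3–C3a bond with its stereocentre still racemic.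

Step 7
Reactants: 9 racemic 2-[4,5-bis(benzyloxy)-3-methoxy-2-(methoxymethoxy)phenyl]-1-(3,4,5-trimethoxyphenyl)propan-1-one
Product: 10 (1S,2S)-2-[4,5-bis(benzyloxy)-3-methoxy-2-(methoxymethoxy)phenyl]-1-(3,4,5-trimethoxyphenyl)propan-1-ol
Conditions: trans-RuCl2[(R)-xylBINAP][(R)-DAIPEN] (1 mol %), KOt-Bu (0.3 equiv), H2 (10 atm), i-PrOH–THF, 25 °C; chromatography to remove the minor diastereomer
Reagents that add atoms: none
Why: Noyori asymmetric hydrogenation run as a dynamic kinetic resolution; the alkoxide (unlike a formic acid/amine medium) racemises the α-aryl ketone through its enolate faster than it is reduced, the (R,R)-catalyst fixes (S) at the carbinol by aryl/alkyl discrimination, hydride transfer anti to the bulky α-aryl group (Felkin–Anh) selects the (S)-ketone, and the minor diastereomer is removed because it would feed the enantiomeric series once the carbinol centre is erased in step 8.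

Step 8
Reactants: 10 (1S,2S)-2-[4,5-bis(benzyloxy)-3-methoxy-2-(methoxymethoxy)phenyl]-1-(3,4,5-trimethoxyphenyl)propan-1-ol
Product: 12 (2S,3S)-5,6-bis(benzyloxy)-7-methoxy-3-methyl-2-(3,4,5-trimethoxyphenyl)-2,3-dihydrobenzofuran, via free phenol 11 (not isolated)
Conditions: TFA–CH2Cl2 (1:9), H2O (5 equiv), 0 °C → rt, stopped at full conversion; aq NaHCO3
Reagents that add atoms: none
Why: Acidolysis of the aryl MOM ether followed by SN1 cyclodehydration; the 3,4,5-trimethoxybenzyl cation formed from the carbinol is captured by the neighbouring phenol on the face that places the aryl group anti to the C3 methyl group, so C2 (S) is dictated by the intact C3 (S) centre, and any cis ether can re-ionise and drain to the more stable trans isomer.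

Step 9
Reactants: 12 (2S,3S)-5,6-bis(benzyloxy)-7-methoxy-3-methyl-2-(3,4,5-trimethoxyphenyl)-2,3-dihydrobenzofuran
Product: 13 (2S,3S)-7-methoxy-3-methyl-2-(3,4,5-trimethoxyphenyl)-2,3-dihydrobenzofuran-5,6-diol
Conditions: H2 (1 atm), 10 % Pd/C, EtOAc, rt, stopped after two equivalents of H2; filtration under argon
Reagents that add atoms: none
Why: Catalytic hydrogenolysis; the two unhindered primary benzyl aryl ethers are cleaved much faster than the secondary ring-bound benzylic C2–O1 bond, so a short run at one atmosphere should spare the dihydrofuran ring and both stereocentres.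

Step 10
Reactants: 13 (2S,3S)-7-methoxy-3-methyl-2-(3,4,5-trimethoxyphenyl)-2,3-dihydrobenzofuran-5,6-diol
Product: 14 (2S,3S)-7-methoxy-3-methyl-2-(3,4,5-trimethoxyphenyl)-2,3-dihydrobenzofuran-5,6-dione
Conditions: Ag2O (3 equiv), Na2SO4, toluene–CH2Cl2 (4:1), 0 °C, dark; cold filtration through Celite, filtrate used at once
Reagents that add atoms: none
Why: Two-electron oxidation of a catechol by silver(I) oxide, a heterogeneous reagent whose spent forms are filtered off, so the quinone, which is stabilised by its two alkoxy groups but carries a vinylogously acidic C3–H, reaches the next flask free of soluble acid, base or nucleophile and with C2 and C3 untouched.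

Step 11
Reactants: 14 (2S,3S)-7-methoxy-3-methyl-2-(3,4,5-trimethoxyphenyl)-2,3-dihydrobenzofuran-5,6-dione; 15 allylboronic acid pinacol ester
Product: 17 (2S,3S,5R)-5-allyl-5-hydroxy-7-methoxy-3-methyl-2-(3,4,5-trimethoxyphenyl)-2,3-dihydrobenzofuran-6(5H)-one, via O-boryl adduct 16 (not isolated)
Conditions: 15 (1.5 equiv), (R)-TRIP [3,3'-bis(2,4,6-triisopropylphenyl)-BINOL hydrogen phosphate] (10 mol %), 4 Å MS, toluene–CH2Cl2, −40 °C; pH 7 buffer, 0 °C; chromatography on deactivated silica, kept cold
Reagents that add atoms: none
Why: Proposed new method: the phosphoric acid hydrogen-bonds to a pinacol oxygen of 15 and raises the Lewis acidity of boron, which binds the C5 carbonyl oxygen at the lone pair next to C4–H, and allyl then passes from boron to C5 through a closed six-membered chair, which enforces 1,2-addition rather than attack at C4 and gives the O-boryl ketol 16 while the acid is released without any ligand exchange. The closest known reactions are the chiral-phosphoric-acid-catalysed allylboration of aldehydes with this same pinacol ester, the diol- or aminophenol-catalysed allylboration of ketones and isatins (cyclic 1,2-dicarbonyls with one deactivated carbonyl) and the non-asymmetric allylindium or allylboron 1,2-addition to ortho-quinones; an acid catalyst is chosen because pinacol esters exchange too slowly with diols in the cold and because amines, alkoxides and methanol would add to 14 or tautomerise it through C3–H to the benzofuran-5,6-diol. No ring is closed, since the cyclohexa-2,4-dienone ring arises from the quinone ring simply by rehybridisation of C5. The only new stereocentre, C5 (R), is set by the catalyst, which must steer allyl to the Si face of C5=O (the face syn to the C2 aryl group): the flat C4–H edge sits axial in the chair beside the acid-bound boronate oxygen, the bulky C6/C7 edge sits equatorial, and the 3,3'-aryl walls of the acid can then tell the two faces apart, C2 and C3 being too remote to help or hinder. Site selectivity between the carbonyls comes from the substrate, because C6=O is the carbonyl of the vinylogous ester O1–C7a=C7–C6=O and is flanked by the 7-OMe group, whereas C5=O is only weakly deactivated through the twisted 7-OMe group and has the small C4–H as neighbour. If facial selectivity is incomplete, the C5 epimers are diastereomers and can be separated at this stage.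

Step 12
Reactants: 17 (2S,3S,5R)-5-allyl-5-hydroxy-7-methoxy-3-methyl-2-(3,4,5-trimethoxyphenyl)-2,3-dihydrobenzofuran-6(5H)-one
Product: 18 (2S,3S,5R)-5-allyl-5,7-dimethoxy-3-methyl-2-(3,4,5-trimethoxyphenyl)-2,3-dihydrobenzofuran-6(5H)-one (CNP0080458.1)
Conditions: MeI (20 equiv), Ag2O (3 equiv), 4 Å MS, CH2Cl2, 0 °C → rt, dark
Reagents that add atoms: methyl iodide CI
Why: Purdie-type methylation; silver(I) activates methyl iodide and takes up iodide while the comparatively acidic α-ketol OH is alkylated without a free alkoxide, which shuts out the anionic oxy-Cope shift of allyl to C3a and the acyloin shift, methyl iodide is too soft to alkylate the vinylogous-ester oxygen, staying at or below room temperature avoids the thermal [3,3] shift to the aryl allyl ether, and C5 stays (R) because its C–O bond is not broken.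

Compound list
1 | 2,3,4-trihydroxybenzaldehyde | O=Cc1ccc(O)c(O)c1O | starting material
2 | 3,4-bis(benzyloxy)-2-hydroxybenzaldehyde | O=Cc1ccc(OCc2ccccc2)c(OCc2ccccc2)c1O | intermediate
3 | 3,4-bis(benzyloxy)-2-methoxybenzaldehyde | O=Cc1ccc(OCc2ccccc2)c(OCc2ccccc2)c1OC | intermediate
4 | 3,4-bis(benzyloxy)-2-methoxyphenyl formate | O=COc1ccc(OCc2ccccc2)c(OCc2ccccc2)c1OC | intermediate
5 | 3,4-bis(benzyloxy)-2-methoxyphenol | Oc1ccc(OCc2ccccc2)c(OCc2ccccc2)c1OC | intermediate
6 | 3,4-bis(benzyloxy)-6-bromo-2-methoxyphenol | Oc1c(Br)cc(OCc2ccccc2)c(OCc2ccccc2)c1OC | intermediate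
7 | 4,5-bis(benzyloxy)-1-bromo-3-methoxy-2-(methoxymethoxy)benzene | COCOc1c(Br)cc(OCc2ccccc2)c(OCc2ccccc2)c1OC | intermediate
8 | 1-(3,4,5-trimethoxyphenyl)propan-1-one | CCC(=O)c1cc(OC)c(OC)c(OC)c1 | starting material
9 | racemic 2-[4,5-bis(benzyloxy)-3-methoxy-2-(methoxymethoxy)phenyl]-1-(3,4,5-trimethoxyphenyl)propan-1-one | CC(C(=O)c1cc(OC)c(OC)c(OC)c1)c1cc(OCc2ccccc2)c(OCc2ccccc2)c(OC)c1OCOC | intermediate
10 | (1S,2S)-2-[4,5-bis(benzyloxy)-3-methoxy-2-(methoxymethoxy)phenyl]-1-(3,4,5-trimethoxyphenyl)propan-1-ol | O[C@H](c1cc(OC)c(OC)c(OC)c1)[C@@H](C)c1cc(OCc2ccccc2)c(OCc2ccccc2)c(OC)c1OCOC | intermediate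
11 | (1S,2S)-2-[4,5-bis(benzyloxy)-2-hydroxy-3-methoxyphenyl]-1-(3,4,5-trimethoxyphenyl)propan-1-ol | O[C@H](c1cc(OC)c(OC)c(OC)c1)[C@@H](C)c1cc(OCc2ccccc2)c(OCc2ccccc2)c(OC)c1O | intermediate
12 | (2S,3S)-5,6-bis(benzyloxy)-7-methoxy-3-methyl-2-(3,4,5-trimethoxyphenyl)-2,3-dihydrobenzofuran | COc1c(OCc2ccccc2)c(OCc2ccccc2)cc2c1O[C@H](c1cc(OC)c(OC)c(OC)c1)[C@H]2C | intermediate
13 | (2S,3S)-7-methoxy-3-methyl-2-(3,4,5-trimethoxyphenyl)-2,3-dihydrobenzofuran-5,6-diol | COc1c(O)c(O)cc2c1O[C@H](c1cc(OC)c(OC)c(OC)c1)[C@H]2C | intermediate
14 | (2S,3S)-7-methoxy-3-methyl-2-(3,4,5-trimethoxyphenyl)-2,3-dihydrobenzofuran-5,6-dione | O=C1C=C2C(=C(OC)C1=O)O[C@H](c1cc(OC)c(OC)c(OC)c1)[C@H]2C | intermediate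
15 | allylboronic acid pinacol ester | C=CCB1OC(C)(C)C(C)(C)O1 | starting material
16 | (2S,3S,5R)-5-allyl-7-methoxy-3-methyl-5-[(4,4,5,5-tetramethyl-1,3,2-dioxaborolan-2-yl)oxy]-2-(3,4,5-trimethoxyphenyl)-2,3-dihydrobenzofuran-6(5H)-one | C=CC[C@@]1(OB3OC(C)(C)C(C)(C)O3)C=C2C(=C(OC)C1=O)O[C@H](c1cc(OC)c(OC)c(OC)c1)[C@H]2C | intermediate
17 | (2S,3S,5R)-5-allyl-5-hydroxy-7-methoxy-3-methyl-2-(3,4,5-trimethoxyphenyl)-2,3-dihydrobenzofuran-6(5H)-one | C=CC[C@@]1(O)C=C2C(=C(OC)C1=O)O[C@H](c1cc(OC)c(OC)c(OC)c1)[C@H]2C | intermediate
18 | (2S,3S,5R)-5-allyl-5,7-dimethoxy-3-methyl-2-(3,4,5-trimethoxyphenyl)-2,3-dihydrobenzofuran-6(5H)-one | C=CC[C@@]1(OC)C=C2C(=C(OC)C1=O)O[C@H](c1cc(OC)c(OC)c(OC)c1)[C@H]2C | target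

Total step count: 12. Longest linear sequence: 12 steps (1 → 18); 8 and 15 are purchased and enter directly.

Steps most likely to fail

1. Step 11. The acid may discriminate poorly between the two faces. Turnover may be slow enough for the quinone to tautomerise, or some allyl may leak to C6. The fallback uses known chemistry, sets out from 14 and comes back at 17. Allylindium sesquibromide, preformed from indium and allyl bromide in THF so that no indium metal meets the quinone, is added to 14 at −20 °C. The indium-mediated allylation of ortho-quinones and other 1,2-diones to α-ketols is established, needs neither acid nor base, and relies on the same substrate bias for C5. Facial control is given up, so 17 should form beside the (5S)-ketol F1. The two are diastereomers, are parted by chromatography on deactivated silica, and 17 goes on to step 12.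

2. Step 12. Alkylation of the hindered tertiary hydroxyl may be so slow that sigmatropic shift of the allyl group or aromatisation overtakes it. The fallback sets out from 13 and comes back at 18. The O–CH3 bond at C5 is made first, on the arene, and the allyl group is brought in afterwards, so no ketol has to be alkylated. Catechol 13 is monomethylated (MeI 1 equiv, Li2CO3, DMF), and the 5-O-methyl ether F2 is separated from the 6-O-methyl ether F3. F2 is then dearomatised with PhI(OCOCF3)2 in CH2Cl2 at −78 °C in the presence of allyltrimethylsilane. This oxidative nucleophilic substitution of 2-alkoxyarenols is known to form ortho-quinol ethers by C–C bond formation at the alkoxy-bearing carbon. Attack at C5 rather than C7 is expected because C5 has the open C4–H side. The step should give 18 beside the C5 epimer of the target F4, to be separated by chromatography.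

3. Step 8. The benzylic cation may lose a proton or undergo a hydride shift to a stilbene, whose re-protonation would erode the C3 configuration. Drainage of the cis ether to trans may also be incomplete. The fallback sets out from 10 and comes back at 12 by substitutions with inversion only. Mitsunobu esterification of 10 with 4-nitrobenzoic acid (PPh3, DIAD, THF) inverts the carbinol to the (1R,2S)-4-nitrobenzoate F5. K2CO3 in MeOH frees the (1R,2S)-alcohol F6. The phenolic MOM ether is removed with NaHSO4 on silica in CH2Cl2 to give the (1R,2S)-phenol F7. An intramolecular Mitsunobu etherification (PPh3, DIAD, THF, 0 °C) then closes O1–C2 with a second inversion to the trans ether 12.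

Further compounds
F1 | step 11 | (2S,3S,5S)-5-allyl-5-hydroxy-7-methoxy-3-methyl-2-(3,4,5-trimethoxyphenyl)-2,3-dihydrobenzofuran-6(5H)-one | C=CC[C@]1(O)C=C2C(=C(OC)C1=O)O[C@H](c1cc(OC)c(OC)c(OC)c1)[C@H]2C
F2 | step 12 | (2S,3S)-5,7-dimethoxy-3-methyl-2-(3,4,5-trimethoxyphenyl)-2,3-dihydrobenzofuran-6-ol | COc1c(O)c(OC)cc2c1O[C@H](c1cc(OC)c(OC)c(OC)c1)[C@H]2C
F3 | step 12 | (2S,3S)-6,7-dimethoxy-3-methyl-2-(3,4,5-trimethoxyphenyl)-2,3-dihydrobenzofuran-5-ol | COc1c(OC)c(O)cc2c1O[C@H](c1cc(OC)c(OC)c(OC)c1)[C@H]2C
F4 | step 12 | (2S,3S,5S)-5-allyl-5,7-dimethoxy-3-methyl-2-(3,4,5-trimethoxyphenyl)-2,3-dihydrobenzofuran-6(5H)-one | C=CC[C@]1(OC)C=C2C(=C(OC)C1=O)O[C@H](c1cc(OC)c(OC)c(OC)c1)[C@H]2C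
F5 | step 8 | (1R,2S)-2-[4,5-bis(benzyloxy)-3-methoxy-2-(methoxymethoxy)phenyl]-1-(3,4,5-trimethoxyphenyl)propyl 4-nitrobenzoate | O=C(O[C@@H](c1cc(OC)c(OC)c(OC)c1)[C@@H](C)c1cc(OCc2ccccc2)c(OCc2ccccc2)c(OC)c1OCOC)c1ccc([N+](=O)[O-])cc1
F6 | step 8 | (1R,2S)-2-[4,5-bis(benzyloxy)-3-methoxy-2-(methoxymethoxy)phenyl]-1-(3,4,5-trimethoxyphenyl)propan-1-ol | O[C@@H](c1cc(OC)c(OC)c(OC)c1)[C@@H](C)c1cc(OCc2ccccc2)c(OCc2ccccc2)c(OC)c1OCOC
F7 | step 8 | (1R,2S)-2-[4,5-bis(benzyloxy)-2-hydroxy-3-methoxyphenyl]-1-(3,4,5-trimethoxyphenyl)propan-1-ol | O[C@@H](c1cc(OC)c(OC)c(OC)c1)[C@@H](C)c1cc(OCc2ccccc2)c(OCc2ccccc2)c(OC)c1O
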